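**Retrosynthetic overview**
1. Target 22 ⇐ aryl TIPS ether 21 ⇐ diazoacetate 20: the γ-lactone is closed last by forming its CH2–CH(O) bond (C3–C3a) through a dirhodium-carbenoid 1,5 C–H insertion into the unfunctionalised OCH2 group of a 3-hydroxyoxolane.
2. Enabling feature: in 20 the C2–H bond of the oxolane ring is α to the ring oxygen O1 (activated) and lies 1,5 and cis to the carbene carbon held by the ester on the fully substituted C3. A five/five ring fusion can only be cis, so C3a is set by C6a.
3. Oxolane 18 ⇐ aldehyde 15 + C11 aryl phosphonium salt 6 (Wittig, then hydrogenation). 15 ⇐ triol 14 ⇐ epoxy alcohol 12 by 5-exo epoxide opening with inversion at the tertiary carbon (sets C5).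
4. 12 ⇐ Sharpless epoxidation of E-allylic alcohol 11 ⇐ alkyne 9 (carboalumination) ⇐ (R)-2-methylglycidol 7 (sets C6a).
5. Ring order: oxolane ring first (step 8), lactone ring last (step 14).

Key step: step 14

Assumption: (R)-2-methylglycidol 7 is taken as a commercial, enantiopure building block. Locants in the text follow oxolane numbering (O1, C2 = OCH2, C3 = carbinol carbon, C4 = CH2, C5 = quaternary ether carbon) and, for 21 and 22, furo[3,2-b]furan-2-one numbering.

**Route**

Step 1
Reactants: 1 4-bromophenol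
Product: 2 (4-bromophenoxy)triisopropylsilane
Conditions: TIPSCl (1.1 equiv), imidazole (2 equiv), DMF, rt
Reagents that add atoms: triisopropylsilyl chloride, CC(C)[Si](Cl)(C(C)C)C(C)C
Why: Standard silylation of a phenol; the bulky aryl silyl ether should survive the organometallic, basic, reductive and carbenoid steps that follow.

Step 2
Reactants: 2 (4-bromophenoxy)triisopropylsilane; 3 1,11-dibromoundecane
Product: 5 [4-(11-bromoundecyl)phenoxy]triisopropylsilane, via aryl Grignard reagent 4 (not isolated)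
Conditions: Mg turnings, THF, reflux; then added to 3 (3 equiv), Li2CuCl4 (3 mol%), THF, −10 to 0 °C
Reagents that add atoms: none
Why: Copper-catalysed coupling of an aryl Grignard reagent with a primary alkyl bromide (Kochi-type coupling), held at the mono-coupling stage by the excess of dibromide.

Step 3
Reactants: 5 [4-(11-bromoundecyl)phenoxy]triisopropylsilane
Product: 6 triphenyl{11-[4-(triisopropylsilyloxy)phenyl]undecyl}phosphonium bromide
Conditions: PPh3 (1.3 equiv), MeCN, reflux
Reagents that add atoms: triphenylphosphine, c1ccc(cc1)P(c1ccccc1)c1ccccc1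
Why: SN2 quaternisation of triphenylphosphine by a primary alkyl bromide.

Step 4
Reactants: 7 (R)-2-methylglycidol
Product: 8 (S)-2-[(benzyloxy)methyl]-2-methyloxirane
Conditions: NaH, BnBr, Bu4NI (cat.), THF, 0 °C to rt
Reagents that add atoms: benzyl bromide, BrCc1ccccc1
Why: Williamson etherification of the primary alkoxide; no bond to the quaternary stereocentre is touched (the descriptor changes from R to S only through the priority rules).

Step 5
Reactants: 8 (S)-2-[(benzyloxy)methyl]-2-methyloxirane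
Product: 9 (S)-1-(benzyloxy)-2-methylpent-4-yn-2-ol
Conditions: LiC≡CH·H2NCH2CH2NH2 (2 equiv), DMSO, rt; H2O
Reagents that add atoms: lithium acetylide (ethylenediamine complex), [Li]C#C
Why: SN2 opening of the 2,2-disubstituted epoxide at its unsubstituted CH2 by acetylide, which leaves the tertiary carbinol stereocentre intact.

Step 6
Reactants: 9 (S)-1-(benzyloxy)-2-methylpent-4-yn-2-ol
Product: 11 (2E,5S)-6-(benzyloxy)-3,5-dimethylhex-2-ene-1,5-diol, via alkenylalane 10 (not isolated)
Conditions: AlMe3 (3.5 equiv), Cp2ZrCl2 (0.25 equiv), CH2Cl2, 0 °C to rt; evaporate; n-BuLi, THF, −78 to 0 °C; (CH2O)n, rt; aqueous work-up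
Reagents that add atoms: trimethylaluminium, C[Al](C)C; formaldehyde (as paraformaldehyde), C=O
Why: Negishi zirconium-catalysed syn-carboalumination puts methyl on the internal alkyne carbon and aluminium on the terminus, and hydroxymethylation of the alkenylalanate with retention should give the E trisubstituted allylic alcohol.

Step 7
Reactants: 11 (2E,5S)-6-(benzyloxy)-3,5-dimethylhex-2-ene-1,5-diol
Product: 12 (2S)-1-(benzyloxy)-2-methyl-3-[(2S,3S)-3-(hydroxymethyl)-2-methyloxiran-2-yl]propan-2-ol
Conditions: Ti(OiPr)4 (0.2 equiv), L-(+)-diethyl tartrate (0.24 equiv), t-BuOOH (2 equiv), 4 Å MS, CH2Cl2, −20 °C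
Reagents that add atoms: tert-butyl hydroperoxide, CC(C)(C)OO
Why: Sharpless asymmetric epoxidation; with the L-(+)-tartrate an E-3,3-disubstituted allylic alcohol of the geraniol type is epoxidised to the (2S,3S)-epoxy alcohol under reagent control, the remote tertiary carbinol having little say.

Step 8
Reactants: 12 (2S)-1-(benzyloxy)-2-methyl-3-[(2S,3S)-3-(hydroxymethyl)-2-methyloxiran-2-yl]propan-2-ol
Product: 14 (1S)-1-[(2R,4S)-4-hydroxy-2,4-dimethyloxolan-2-yl]ethane-1,2-diol, via epoxy triol 13 (not isolated)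
Conditions: H2 (1 atm), 10% Pd/C, EtOAc, rt; filter; CSA (0.1 equiv), CH2Cl2, 0 °C
Reagents that add atoms: none
Why: Hydrogenolysis frees the primary hydroxyl, which under acid catalysis should open the epoxide 5-exo-tet at the tertiary carbon with inversion, so that the (S)-epoxide carbon becomes the quaternary ring carbon with the side chain trans to the ring hydroxyl.

Step 9
Reactants: 14 (1S)-1-[(2R,4S)-4-hydroxy-2,4-dimethyloxolan-2-yl]ethane-1,2-diol
Product: 15 (2R,4S)-4-hydroxy-2,4-dimethyloxolane-2-carbaldehyde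
Conditions: NaIO4 on silica gel, CH2Cl2, rt
Reagents that add atoms: none
Why: Malaprade glycol cleavage touches only the vicinal diol, and the quaternary α-alkoxy aldehyde cannot epimerise.

Step 10
Reactants: 15 (2R,4S)-4-hydroxy-2,4-dimethyloxolane-2-carbaldehyde; 6 triphenyl{11-[4-(triisopropylsilyloxy)phenyl]undecyl}phosphonium bromide
Product: 17 (3S,5R)-3,5-dimethyl-5-{(1Z)-12-[4-(triisopropylsilyloxy)phenyl]dodec-1-en-1-yl}oxolan-3-ol, via phosphonium ylide 16 (not isolated)
Conditions: 6 (2.2 equiv), NaN(SiMe3)2 (2.1 equiv), THF, 0 °C; then 15, −78 °C to rt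
Reagents that add atoms: none
Why: Wittig olefination of a non-enolisable aldehyde with a non-stabilised ylide; the excess ylide covers the free tertiary hydroxyl and the olefin geometry is of no consequence.

Step 11
Reactants: 17 (3S,5R)-3,5-dimethyl-5-{(1Z)-12-[4-(triisopropylsilyloxy)phenyl]dodec-1-en-1-yl}oxolan-3-ol
Product: 18 (3S,5S)-3,5-dimethyl-5-{12-[4-(triisopropylsilyloxy)phenyl]dodecyl}oxolan-3-ol
Conditions: H2 (1 atm), 10% Pd/C, EtOAc, rt
Reagents that add atoms: none
Why: Heterogeneous hydrogenation of a disubstituted alkene, to which the aryl silyl ether and the tertiary alcohol are inert (the C5 descriptor changes from R to S by the priority rules only).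

Step 12
Reactants: 18 (3S,5S)-3,5-dimethyl-5-{12-[4-(triisopropylsilyloxy)phenyl]dodecyl}oxolan-3-ol
Product: 19 (3S,5S)-3,5-dimethyl-5-{12-[4-(triisopropylsilyloxy)phenyl]dodecyl}oxolan-3-yl 2-bromoacetate
Conditions: BrCH2COBr (2 equiv), pyridine (3 equiv), CH2Cl2, 0 °C to rt
Reagents that add atoms: bromoacetyl bromide, BrCC(Br)=O
Why: Acylation of the tertiary alcohol by a highly reactive acid bromide with pyridine as base.

Step 13
Reactants: 19 (3S,5S)-3,5-dimethyl-5-{12-[4-(triisopropylsilyloxy)phenyl]dodecyl}oxolan-3-yl 2-bromoacetate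
Product: 20 (3S,5S)-3,5-dimethyl-5-{12-[4-(triisopropylsilyloxy)phenyl]dodecyl}oxolan-3-yl 2-diazoacetate
Conditions: TsNHNHTs (2 equiv), DBU (5 equiv), THF, 0 °C
Reagents that add atoms: N,N'-ditosylhydrazine, Cc1ccc(cc1)S(=O)(=O)NNS(=O)(=O)c1ccc(C)cc1
Why: Diazoacetate synthesis by N-alkylation of N,N'-ditosylhydrazine with the bromoacetate and base-induced loss of two sulfinate groups, a method that tolerates hindered esters.

Step 14
Reactants: 20 (3S,5S)-3,5-dimethyl-5-{12-[4-(triisopropylsilyloxy)phenyl]dodecyl}oxolan-3-yl 2-diazoacetate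
Product: 21 (3aS,5S,6aS)-5,6a-dimethyl-5-{12-[4-(triisopropylsilyloxy)phenyl]dodecyl}tetrahydrofuro[3,2-b]furan-2(3H)-one
Conditions: Rh2(cap)4 (dirhodium tetrakis(caprolactamate), 1 mol%), CH2Cl2, reflux, slow addition of 20 over 10 h (final about 0.01 M)
Reagents that add atoms: none
Why: The divalent rhodium carboxamidate expels N2 from the diazoacetate to give an electrophilic rhodium carbenoid, which should insert through a concerted, hydride-transfer-like three-centre transition state into the C2–H bond of the oxolane and so form the CH2–CH(O) bond of the lactone. The closest known reaction type is the dirhodium carboxamidate-catalysed intramolecular 1,5 C–H insertion of alkyl diazoacetates into C–H bonds next to an ether oxygen, which gives β-alkoxy-γ-butyrolactones, bicyclic ones included when the diazoacetate sits on a cyclic ether. The γ-lactone ring is closed in the fused mode by 1,5-insertion through a five-membered cyclic transition state, the carbene carbon being tied to C3 by the ester. The new stereocentre C3a is controlled by the substrate alone, because insertion goes with retention at carbon and only the C2 hydrogen cis to the C3 oxygen can be reached, a five/five fusion being necessarily cis. The step needs site selectivity for C2–H over the C4 methylene and the C3 methyl group, which are also 1,5 to the carbene; it is secured because C2–H is activated by the adjacent ring oxygen, whereas C4–H is β to two oxygens and flanked by two quaternary carbons, the methyl C–H bonds are primary, and C3 carries no hydrogen that could lead to a β-lactone. Slow addition to the electron-rich carboxamidate catalyst should suppress carbene dimerisation and attack on the ring oxygen.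

Step 15
Reactants: 21 (3aS,5S,6aS)-5,6a-dimethyl-5-{12-[4-(triisopropylsilyloxy)phenyl]dodecyl}tetrahydrofuro[3,2-b]furan-2(3H)-one
Product: 22 plakortone N, (3aS,5S,6aS)-5-[12-(4-hydroxyphenyl)dodecyl]-5,6a-dimethyltetrahydrofuro[3,2-b]furan-2(3H)-one
Conditions: Bu4NF (1.2 equiv), AcOH (1.2 equiv), THF, 0 °C
Reagents that add atoms: none
Why: Fluoride cleavage of the aryl silyl ether, buffered with acetic acid so that the lactone and its β-alkoxy carbonyl unit do not meet free base.

**Compound list**
1 | 4-bromophenol | Oc1ccc(Br)cc1 | starting material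
2 | (4-bromophenoxy)triisopropylsilane | CC(C)[Si](Oc1ccc(Br)cc1)(C(C)C)C(C)C | intermediate
3 | 1,11-dibromoundecane | BrCCCCCCCCCCCBr | starting material
4 | [4-(triisopropylsilyloxy)phenyl]magnesium bromide (formed in situ) | CC(C)[Si](Oc1ccc([Mg]Br)cc1)(C(C)C)C(C)C | intermediate
5 | [4-(11-bromoundecyl)phenoxy]triisopropylsilane | CC(C)[Si](Oc1ccc(CCCCCCCCCCCBr)cc1)(C(C)C)C(C)C | intermediate
6 | triphenyl{11-[4-(triisopropylsilyloxy)phenyl]undecyl}phosphonium bromide | CC(C)[Si](Oc1ccc(CCCCCCCCCCC[P+](c2ccccc2)(c2ccccc2)c2ccccc2)cc1)(C(C)C)C(C)C.[Br-] | intermediate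
7 | (R)-2-methylglycidol, [(2R)-2-methyloxiran-2-yl]methanol | C[C@@]1(CO)CO1 | starting material
8 | (S)-2-[(benzyloxy)methyl]-2-methyloxirane | C[C@@]1(COCc2ccccc2)CO1 | intermediate
9 | (S)-1-(benzyloxy)-2-methylpent-4-yn-2-ol | C#CC[C@](C)(O)COCc1ccccc1 | intermediate
10 | (E)-alkenyldimethylalane of 9 as its dimethylaluminium alkoxide (formed in situ) | C[Al](C)/C=C(\C)C[C@@](C)(COCc1ccccc1)O[Al](C)C | intermediate
11 | (2E,5S)-6-(benzyloxy)-3,5-dimethylhex-2-ene-1,5-diol | OC/C=C(\C)C[C@](C)(O)COCc1ccccc1 | intermediate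
12 | (2S)-1-(benzyloxy)-2-methyl-3-[(2S,3S)-3-(hydroxymethyl)-2-methyloxiran-2-yl]propan-2-ol | OC[C@@H]1O[C@@]1(C)C[C@](C)(O)COCc1ccccc1 | intermediate
13 | (2S)-3-[(2S,3S)-3-(hydroxymethyl)-2-methyloxiran-2-yl]-2-methylpropane-1,2-diol (formed in situ) | OC[C@@H]1O[C@@]1(C)C[C@](C)(O)CO | intermediate
14 | (1S)-1-[(2R,4S)-4-hydroxy-2,4-dimethyloxolan-2-yl]ethane-1,2-diol | C[C@]1([C@@H](O)CO)C[C@](C)(O)CO1 | intermediate
15 | (2R,4S)-4-hydroxy-2,4-dimethyloxolane-2-carbaldehyde | C[C@]1(C=O)C[C@](C)(O)CO1 | intermediate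
16 | triphenyl{11-[4-(triisopropylsilyloxy)phenyl]undecylidene}phosphorane (formed in situ) | CC(C)[Si](Oc1ccc(CCCCCCCCCCC=P(c2ccccc2)(c2ccccc2)c2ccccc2)cc1)(C(C)C)C(C)C | intermediate
17 | (3S,5R)-3,5-dimethyl-5-{(1Z)-12-[4-(triisopropylsilyloxy)phenyl]dodec-1-en-1-yl}oxolan-3-ol | C[C@]1(/C=C\CCCCCCCCCCc2ccc(O[Si](C(C)C)(C(C)C)C(C)C)cc2)C[C@](C)(O)CO1 | intermediate
18 | (3S,5S)-3,5-dimethyl-5-{12-[4-(triisopropylsilyloxy)phenyl]dodecyl}oxolan-3-ol | C[C@]1(CCCCCCCCCCCCc2ccc(O[Si](C(C)C)(C(C)C)C(C)C)cc2)C[C@](C)(O)CO1 | intermediate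
19 | (3S,5S)-3,5-dimethyl-5-{12-[4-(triisopropylsilyloxy)phenyl]dodecyl}oxolan-3-yl 2-bromoacetate | C[C@]1(CCCCCCCCCCCCc2ccc(O[Si](C(C)C)(C(C)C)C(C)C)cc2)C[C@](C)(OC(=O)CBr)CO1 | intermediate
20 | (3S,5S)-3,5-dimethyl-5-{12-[4-(triisopropylsilyloxy)phenyl]dodecyl}oxolan-3-yl 2-diazoacetate | C[C@]1(CCCCCCCCCCCCc2ccc(O[Si](C(C)C)(C(C)C)C(C)C)cc2)C[C@](C)(OC(=O)C=[N+]=[N-])CO1 | intermediate
21 | (3aS,5S,6aS)-5,6a-dimethyl-5-{12-[4-(triisopropylsilyloxy)phenyl]dodecyl}tetrahydrofuro[3,2-b]furan-2(3H)-one | C[C@]1(CCCCCCCCCCCCc2ccc(O[Si](C(C)C)(C(C)C)C(C)C)cc2)C[C@]2(C)OC(=O)C[C@@H]2O1 | intermediate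
22 | plakortone N, (3aS,5S,6aS)-5-[12-(4-hydroxyphenyl)dodecyl]-5,6a-dimethyltetrahydrofuro[3,2-b]furan-2(3H)-one | C[C@]1(CCCCCCCCCCCCc2ccc(O)cc2)C[C@]2(C)OC(=O)C[C@@H]2O1 | target

**Summary**
Total step count: 15. Longest linear sequence: 12 steps (7 to 22, steps 4 to 15).

**Steps most likely to fail**

1. Step 14. What may go wrong: the carbenoid is used up by dimerisation or by attack on the ring oxygen (oxonium ylide and its rearrangement), or it inserts at the C4 methylene, before it reaches the C2–H bond. The fallback uses a two-acceptor carbenoid of known behaviour and removes the extra ester afterwards. It sets out from 18: acylation with methyl malonyl chloride and pyridine should give the mixed malonate methyl (3S,5S)-3,5-dimethyl-5-{12-[4-(triisopropylsilyloxy)phenyl]dodecyl}oxolan-3-yl propanedioate F1. Diazo transfer (4-acetamidobenzenesulfonyl azide, Et3N, MeCN) should give the diazomalonate F2. Rh2(OAc)4 (dirhodium tetraacetate, 1 mol%) in refluxing CH2Cl2 should close the lactone at the same C–H bond to methyl (3aS,5S,6aS)-5,6a-dimethyl-2-oxo-5-{12-[4-(triisopropylsilyloxy)phenyl]dodecyl}hexahydrofuro[3,2-b]furan-3-carboxylate F3 (both C3 epimers). Krapcho demethoxycarbonylation (LiCl, wet DMSO, 130 °C) comes back to the route at 21.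

2. Step 6. What may go wrong: sluggish or regiochemically impure carboalumination next to the aluminium alkoxide, and protonolysis of the alkenylalanate instead of hydroxymethylation. The fallback builds the trisubstituted olefin by trans-hydroalumination, iodination and methyl coupling. It sets out from 9: double deprotonation (n-BuLi, THF, −78 °C) and addition to paraformaldehyde should give (5S)-6-(benzyloxy)-5-methylhex-2-yne-1,5-diol F4. Hydroxyl-directed trans-hydroalumination with NaAlH2(OCH2CH2OMe)2 (THF, 0 °C) and iodination (I2, −78 °C) should give (2Z,5S)-6-(benzyloxy)-3-iodo-5-methylhex-2-ene-1,5-diol F5. Coupling with Me2CuLi (excess, Et2O, 0 °C), which goes with retention of olefin geometry, comes back at 11.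

3. Step 12. What may go wrong: slow acylation of the hindered tertiary hydroxyl, with ionisation or elimination at the tertiary carbinol under the acidic by-product. The fallback installs the diazo ester by acetoacetylation, diazo transfer and deacetylation. It sets out from 18: heating with 2,2,6-trimethyl-4H-1,3-dioxin-4-one (xylene, 140 °C, acetylketene transfer) should give the acetoacetate (3S,5S)-3,5-dimethyl-5-{12-[4-(triisopropylsilyloxy)phenyl]dodecyl}oxolan-3-yl 3-oxobutanoate F6. Diazo transfer (4-acetamidobenzenesulfonyl azide, Et3N, MeCN) should give the 2-diazo-3-oxobutanoate F7. Deacetylation with pyrrolidine (MeCN, rt) comes back at 20, with 19 bypassed.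

Further compounds
F1 | step 14 | methyl (3S,5S)-3,5-dimethyl-5-{12-[4-(triisopropylsilyloxy)phenyl]dodecyl}oxolan-3-yl propanedioate | C[C@]1(CCCCCCCCCCCCc2ccc(O[Si](C(C)C)(C(C)C)C(C)C)cc2)C[C@](C)(OC(=O)CC(=O)OC)CO1
F2 | step 14 | methyl (3S,5S)-3,5-dimethyl-5-{12-[4-(triisopropylsilyloxy)phenyl]dodecyl}oxolan-3-yl 2-diazopropanedioate | C[C@]1(CCCCCCCCCCCCc2ccc(O[Si](C(C)C)(C(C)C)C(C)C)cc2)C[C@](C)(OC(=O)C(=[N+]=[N-])C(=O)OC)CO1
F3 | step 14 | methyl (3aS,5S,6aS)-5,6a-dimethyl-2-oxo-5-{12-[4-(triisopropylsilyloxy)phenyl]dodecyl}hexahydrofuro[3,2-b]furan-3-carboxylate | C[C@]1(CCCCCCCCCCCCc2ccc(O[Si](C(C)C)(C(C)C)C(C)C)cc2)C[C@]2(C)OC(=O)C(C(=O)OC)[C@@H]2O1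
F4 | step 6 | (5S)-6-(benzyloxy)-5-methylhex-2-yne-1,5-diol | OCC#CC[C@](C)(O)COCc1ccccc1
F5 | step 6 | (2Z,5S)-6-(benzyloxy)-3-iodo-5-methylhex-2-ene-1,5-diol | OC/C=C(\I)C[C@](C)(O)COCc1ccccc1
F6 | step 12 | (3S,5S)-3,5-dimethyl-5-{12-[4-(triisopropylsilyloxy)phenyl]dodecyl}oxolan-3-yl 3-oxobutanoate | C[C@]1(CCCCCCCCCCCCc2ccc(O[Si](C(C)C)(C(C)C)C(C)C)cc2)C[C@](C)(OC(=O)CC(C)=O)CO1
F7 | step 12 | (3S,5S)-3,5-dimethyl-5-{12-[4-(triisopropylsilyloxy)phenyl]dodecyl}oxolan-3-yl 2-diazo-3-oxobutanoate | C[C@]1(CCCCCCCCCCCCc2ccc(O[Si](C(C)C)(C(C)C)C(C)C)cc2)C[C@](C)(OC(=O)C(=[N+]=[N-])C(C)=O)CO1
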